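Everything rests on cutting two bonds of the ring B phthalide at once: C3–B, a stand-in for the lactol C3–OH, and O2–C1. Lactol carbon C3 racemises through its open formyl-acid tautomer, and with boron in place of hydroxyl that escape is closed. In one operation a chiral bisphosphine-ligated Cu–Bpin species adds to the aldehyde of an ortho-formyl methyl benzoate. The alkoxide so formed closes the lactone on the neighbouring ester, giving the ring, the C–B bond and the stereocentre. The precursor already holds the ring A benzylic ester and carries both phenols as TBS ethers. Desilylation and a stereoretentive C–B oxidation, done last, complete the target.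

Key step: step 12

Numbering used: phthalide C1 (lactone C=O), O2, C3, C3a, C4, C5, C6, C7, C7a. Ring A is the 2-hydroxy-4-methoxy-3,6-dimethylbenzoyl unit and ring B is the benzo ring of the phthalide.
Remark on the chemistry: the sense of induction cannot be predicted with confidence for this hindered aromatic aldehyde, so the ligand antipode that sends boron to the Si face is meant. It is written as (R)-DTBM-SEGPHOS, and both antipodes are commercial.
Remark on the chemistry: 3-hydroxyphthalides equilibrate with the open formyl acid, so the single enantiomer of the target is assumed to persist only in cold, neutral, preferably aprotic media and is handled accordingly.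

Step 1
Reactants: 1 3,5-dimethoxybenzaldehyde
Product: 2 2-(3,5-dimethoxyphenyl)-1,3-dioxolane
Conditions: HOCH2CH2OH, p-TsOH·H2O (cat.), toluene, reflux, Dean–Stark trap
Reagents that add atoms: ethylene glycol, OCCO
Why: Acid-catalysed acetalisation with azeotropic removal of water masks the aldehyde against the organolithium reagents of steps 2 and 5.

Step 2
Reactants: 2 2-(3,5-dimethoxyphenyl)-1,3-dioxolane
Product: 4 4-(1,3-dioxolan-2-yl)-2,6-dimethoxybenzaldehyde, via aryllithium 3 (not isolated)
Conditions: n-BuLi (1.1 equiv), THF, 0 °C; DMF, −78 °C to rt; H2O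
Reagents that add atoms: N,N-dimethylformamide, CN(C)C=O
Why: Directed ortho metalation takes the most acidic ring hydrogen, the one flanked by both methoxy groups, and formylation of the aryllithium with DMF puts the future C6 side-chain carbon there.

Step 3
Reactants: 4 4-(1,3-dioxolan-2-yl)-2,6-dimethoxybenzaldehyde
Product: 5 3-bromo-4-(1,3-dioxolan-2-yl)-2,6-dimethoxybenzaldehyde
Conditions: NBS (1.0 equiv), MeCN, 0 °C to rt, dark
Reagents that add atoms: N-bromosuccinimide, O=C1CCC(=O)N1Br
Why: Electrophilic aromatic bromination has only two free positions to choose from, which are equivalent by symmetry (ortho and para to methoxy, meta to the formyl group), and the formyl group shields its own ring carbon from ipso attack.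

Step 4
Reactants: 5 3-bromo-4-(1,3-dioxolan-2-yl)-2,6-dimethoxybenzaldehyde
Product: 6 [3-bromo-4-(1,3-dioxolan-2-yl)-2,6-dimethoxyphenyl]methanol
Conditions: NaBH4, MeOH, 0 °C
Reagents that add atoms: none
Why: Borohydride reduction converts the free aldehyde into the primary benzylic alcohol and leaves the acetal and the aryl bromide alone.

Step 5
Reactants: 6 [3-bromo-4-(1,3-dioxolan-2-yl)-2,6-dimethoxyphenyl]methanol
Product: 9 3-hydroxy-6-(hydroxymethyl)-5,7-dimethoxyisobenzofuran-1(3H)-one (racemic lactol), via dilithio species 7 (not isolated), via acetal acid 8 (not isolated)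
Conditions: n-BuLi (2.2 equiv), THF, −78 °C; CO2 (g), −78 to 0 °C; 1 M HCl, THF, rt
Reagents that add atoms: carbon dioxide, O=C=O; water, O
Why: Deprotonation of the alcohol and bromine–lithium exchange give an aryllithium held by the acetal and methoxy oxygens, and carboxylation followed by acetal hydrolysis unveils the ortho-formyl acid, which rests as its racemic ring tautomer (this C3 centre is erased again in step 6).

Step 6
Reactants: 9 3-hydroxy-6-(hydroxymethyl)-5,7-dimethoxyisobenzofuran-1(3H)-one
Product: 10 methyl 6-formyl-3-(hydroxymethyl)-2,4-dimethoxybenzoate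
Conditions: K2CO3 (1.1 equiv), MeI (1.2 equiv), DMF, rt
Reagents that add atoms: iodomethane, CI
Why: SN2 alkylation of the carboxylate of the open tautomer gives the normal methyl ester rather than the pseudo ester that acid and methanol would give, and the neutral primary alcohol is not alkylated under these conditions.

Step 7
Reactants: 11 methyl 2,4-dihydroxy-3,6-dimethylbenzoate (atraric acid)
Product: 12 methyl 2-hydroxy-4-methoxy-3,6-dimethylbenzoate
Conditions: K2CO3 (1.1 equiv), MeI (1.1 equiv), acetone, reflux
Reagents that add atoms: iodomethane, CI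
Why: Williamson etherification is selective for the C4 phenol because the C2 phenol is tied up in a hydrogen bond to the ester carbonyl and is flanked on both sides.

Step 8
Reactants: 12 methyl 2-hydroxy-4-methoxy-3,6-dimethylbenzoate
Product: 13 2-hydroxy-4-methoxy-3,6-dimethylbenzoic acid
Conditions: KOH (6 equiv), DMSO–H2O, 90 °C; then cold 2 M HCl, 0 °C
Reagents that add atoms: potassium hydroxide, [K+].[OH-]
Why: Forcing saponification in a dipolar aprotic medium overcomes the double ortho substitution, the carboxylate is safe from decarboxylation while hot, and the free acid is liberated only in the cold.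

Step 9
Reactants: 10 methyl 6-formyl-3-(hydroxymethyl)-2,4-dimethoxybenzoate; 13 2-hydroxy-4-methoxy-3,6-dimethylbenzoic acid
Product: 14 [4-formyl-2,6-dimethoxy-3-(methoxycarbonyl)phenyl]methyl 2-hydroxy-4-methoxy-3,6-dimethylbenzoate
Conditions: PPh3, DIAD, THF, 0 °C to rt
Reagents that add atoms: none
Why: Mitsunobu esterification forms the ester by SN2 attack of the carboxylate of 13 on the activated primary benzylic carbon, which sidesteps acyl addition at the doubly ortho-substituted ring A carbonyl, exploits the acidity gap between acid and hydrogen-bonded phenol, and makes the ring A ester the only protection the CH2OH ever needs (a benzyl-type ether would not outlast BCl3 in step 10).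

Step 10
Reactants: 14 [4-formyl-2,6-dimethoxy-3-(methoxycarbonyl)phenyl]methyl 2-hydroxy-4-methoxy-3,6-dimethylbenzoate
Product: 15 [4-formyl-2-hydroxy-6-methoxy-3-(methoxycarbonyl)phenyl]methyl 2-hydroxy-4-methoxy-3,6-dimethylbenzoate
Conditions: BCl3 (3 equiv), CH2Cl2, −78 to 0 °C; then 1 M HCl, 0 °C
Reagents that add atoms: none
Why: In this chelation-controlled aryl methyl ether cleavage, BCl3 held between the methyl ester carbonyl and the adjacent methoxy oxygen delivers chloride to that methyl group only, the other two methoxy groups have no ortho carbonyl, and ionisation of the benzylic ester is held back by the para formyl and meta ester groups.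

Step 11
Reactants: 15 [4-formyl-2-hydroxy-6-methoxy-3-(methoxycarbonyl)phenyl]methyl 2-hydroxy-4-methoxy-3,6-dimethylbenzoate
Product: 16 [2-(tert-butyldimethylsilyloxy)-4-formyl-6-methoxy-3-(methoxycarbonyl)phenyl]methyl 2-(tert-butyldimethylsilyloxy)-4-methoxy-3,6-dimethylbenzoate
Conditions: TBSOTf (3 equiv), 2,6-lutidine (4 equiv), CH2Cl2, 0 °C to rt
Reagents that add atoms: tert-butyldimethylsilyl triflate, CC(C)(C)[Si](C)(C)OS(=O)(=O)C(F)(F)F
Why: Silylation with the triflate overcomes the hydrogen bonding and double ortho substitution of both phenols in one operation, and the weak, hindered base avoids phenoxide-driven loss of the ring A carboxylate.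

Step 12
Reactants: 16 [2-(tert-butyldimethylsilyloxy)-4-formyl-6-methoxy-3-(methoxycarbonyl)phenyl]methyl 2-(tert-butyldimethylsilyloxy)-4-methoxy-3,6-dimethylbenzoate; 17 bis(pinacolato)diboron
Product: 19 [(3S)-7-(tert-butyldimethylsilyloxy)-5-methoxy-1-oxo-3-(4,4,5,5-tetramethyl-1,3,2-dioxaborolan-2-yl)-1,3-dihydroisobenzofuran-6-yl]methyl 2-(tert-butyldimethylsilyloxy)-4-methoxy-3,6-dimethylbenzoate, via α-boryl copper alkoxide 18 (not isolated)
Conditions: CuCl (5 mol %), (R)-DTBM-SEGPHOS (5.5 mol %), KOt-Bu (5 mol %), 17 (1.2 equiv), THF, −20 to 0 °C, no protic additive; filtration through neutral silica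
Reagents that add atoms: bis(pinacolato)diboron 17, CC1(C)OB(OC1(C)C)B1OC(C)(C)C(C)(C)O1
Why: Proposed new method: the complex LCu–Bpin (L = the bisphosphine), made from LCuOt-Bu and 17, should insert the formyl C=O of 16 with boron going to carbon (C3–B) and copper to oxygen, giving alkoxide 18. This alkoxide sits beside the methyl ester, whose carbonyl is twisted out of the ring plane by its two ortho neighbours, and should attack it in a 5-exo-trig acyl substitution (O2–C1) that expels LCuOMe, which 17 turns back into LCu–Bpin with loss of MeOBpin, so no free alkoxide builds up. The closest known reaction types are the enantioselective 1,2-borylation of aldehydes by monovalent copper with chiral bisphosphines and the lactonisation of ortho-ester benzylic alkoxides to phthalides, and their union to a 3-borylphthalide is not known. C3 is set by the ligand, which must present boron to the Si face of the aldehyde to give the 3S boronate, the same arrangement in space as the 3R lactol because boron ranks below C3a whereas hydroxyl ranks above it. The aldehyde is chosen over the two esters because it is far more electrophilic, only the methyl ester lies within reach of the new alkoxide, and fast acylation of 18 should outrun the carbon-to-oxygen boryl shift and the loss of configuration typical of benzylic α-boryl alkoxides. Both phenols are silylated so that no acidic OH can protonate LCu–Bpin (which would open a copper hydride path to plain aldehyde reduction) and no C7 phenoxide can expel the ring A carboxylate through a quinone methide.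

Step 13
Reactants: 19 (3S)-bis-TBS 3-borylphthalide ester
Product: 20 [(3S)-7-hydroxy-5-methoxy-1-oxo-3-(4,4,5,5-tetramethyl-1,3,2-dioxaborolan-2-yl)-1,3-dihydroisobenzofuran-6-yl]methyl 2-hydroxy-4-methoxy-3,6-dimethylbenzoate
Conditions: HF·pyridine, pyridine, THF, 0 °C (polypropylene vessel); NaH2PO4/Na2HPO4 buffer (pH 7)
Reagents that add atoms: none
Why: Fluoride-mediated cleavage of aryl silyl ethers, fast here because both phenoxides are conjugated with an ortho carbonyl, is run in an acidic buffered medium that neither removes the acidic C3–H nor opens the lactone, so the C3–B centre should pass unchanged, and any boron–fluorine exchange would be harmless because such species are oxidised in the same way in step 14.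

Step 14
Reactants: 20 (3S)-3-borylphthalide ester with both phenols free
Product: 22 [(3R)-3,7-dihydroxy-5-methoxy-1-oxo-1,3-dihydroisobenzofuran-6-yl]methyl 2-hydroxy-4-methoxy-3,6-dimethylbenzoate (CNP0398000.1), via O-boryl lactol 21 (not isolated)
Conditions: 30% aq H2O2 (2 equiv), NaH2PO4/Na2HPO4 buffer (pH 7), THF, 0 °C; cold EtOAc extraction, evaporation below 0 °C, storage at −78 °C
Reagents that add atoms: hydrogen peroxide, OO
Why: In this stereoretentive boronate oxidation, hydroperoxide adds to boron and C3 migrates from boron to oxygen with retention to give borate 21, whose B–O bond hydrolyses without touching C3–O, so the 3S boronate maps onto the 3R lactol, while neutral pH, low temperature and short contact time restrain ring–chain tautomerism.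

Compound list
1 | 3,5-dimethoxybenzaldehyde | COc1cc(C=O)cc(OC)c1 | starting material
2 | 2-(3,5-dimethoxyphenyl)-1,3-dioxolane | COc1cc(cc(OC)c1)C1OCCO1 | intermediate
3 | [4-(1,3-dioxolan-2-yl)-2,6-dimethoxyphenyl]lithium | [Li]c1c(OC)cc(cc1OC)C1OCCO1 | intermediate
4 | 4-(1,3-dioxolan-2-yl)-2,6-dimethoxybenzaldehyde | COc1cc(cc(OC)c1C=O)C1OCCO1 | intermediate
5 | 3-bromo-4-(1,3-dioxolan-2-yl)-2,6-dimethoxybenzaldehyde | COc1cc(C2OCCO2)c(Br)c(OC)c1C=O | intermediate
6 | [3-bromo-4-(1,3-dioxolan-2-yl)-2,6-dimethoxyphenyl]methanol | COc1cc(C2OCCO2)c(Br)c(OC)c1CO | intermediate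
7 | lithium [4-(1,3-dioxolan-2-yl)-3-lithio-2,6-dimethoxyphenyl]methoxide | COc1cc(C2OCCO2)c([Li])c(OC)c1CO[Li] | intermediate
8 | 6-(1,3-dioxolan-2-yl)-3-(hydroxymethyl)-2,4-dimethoxybenzoic acid | COc1cc(C2OCCO2)c(C(=O)O)c(OC)c1CO | intermediate
9 | 3-hydroxy-6-(hydroxymethyl)-5,7-dimethoxyisobenzofuran-1(3H)-one, racemic | COc1cc2C(O)OC(=O)c2c(OC)c1CO | intermediate
10 | methyl 6-formyl-3-(hydroxymethyl)-2,4-dimethoxybenzoate | COC(=O)c1c(C=O)cc(OC)c(CO)c1OC | intermediate
11 | methyl 2,4-dihydroxy-3,6-dimethylbenzoate (atraric acid) | COC(=O)c1c(C)cc(O)c(C)c1O | starting material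
12 | methyl 2-hydroxy-4-methoxy-3,6-dimethylbenzoate | COC(=O)c1c(C)cc(OC)c(C)c1O | intermediate
13 | 2-hydroxy-4-methoxy-3,6-dimethylbenzoic acid | OC(=O)c1c(C)cc(OC)c(C)c1O | intermediate
14 | [4-formyl-2,6-dimethoxy-3-(methoxycarbonyl)phenyl]methyl 2-hydroxy-4-methoxy-3,6-dimethylbenzoate | COc1cc(C)c(C(=O)OCc2c(OC)cc(C=O)c(C(=O)OC)c2OC)c(O)c1C | intermediate
15 | [4-formyl-2-hydroxy-6-methoxy-3-(methoxycarbonyl)phenyl]methyl 2-hydroxy-4-methoxy-3,6-dimethylbenzoate | COc1cc(C)c(C(=O)OCc2c(OC)cc(C=O)c(C(=O)OC)c2O)c(O)c1C | intermediate
16 | [2-(tert-butyldimethylsilyloxy)-4-formyl-6-methoxy-3-(methoxycarbonyl)phenyl]methyl 2-(tert-butyldimethylsilyloxy)-4-methoxy-3,6-dimethylbenzoate (key-step precursor) | COc1cc(C)c(C(=O)OCc2c(OC)cc(C=O)c(C(=O)OC)c2O[Si](C)(C)C(C)(C)C)c(O[Si](C)(C)C(C)(C)C)c1C | intermediate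
17 | bis(pinacolato)diboron | CC1(C)OB(OC1(C)C)B1OC(C)(C)C(C)(C)O1 | starting material
18 | (S)-α-boryl copper alkoxide from 16 (bisphosphine on copper omitted) | COc1cc(C)c(C(=O)OCc2c(OC)cc([C@@H](O[Cu])B3OC(C)(C)C(C)(C)O3)c(C(=O)OC)c2O[Si](C)(C)C(C)(C)C)c(O[Si](C)(C)C(C)(C)C)c1C | intermediate
19 | [(3S)-7-(tert-butyldimethylsilyloxy)-5-methoxy-1-oxo-3-(pinacolboryl)-1,3-dihydroisobenzofuran-6-yl]methyl 2-(tert-butyldimethylsilyloxy)-4-methoxy-3,6-dimethylbenzoate (key-step product) | COc1cc(C)c(C(=O)OCc2c(OC)cc3c(c2O[Si](C)(C)C(C)(C)C)C(=O)O[C@H]3B2OC(C)(C)C(C)(C)O2)c(O[Si](C)(C)C(C)(C)C)c1C | intermediate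
20 | [(3S)-7-hydroxy-5-methoxy-1-oxo-3-(pinacolboryl)-1,3-dihydroisobenzofuran-6-yl]methyl 2-hydroxy-4-methoxy-3,6-dimethylbenzoate | COc1cc(C)c(C(=O)OCc2c(OC)cc3c(c2O)C(=O)O[C@H]3B2OC(C)(C)C(C)(C)O2)c(O)c1C | intermediate
21 | [(3R)-7-hydroxy-5-methoxy-1-oxo-3-(pinacolboryloxy)-1,3-dihydroisobenzofuran-6-yl]methyl 2-hydroxy-4-methoxy-3,6-dimethylbenzoate | COc1cc(C)c(C(=O)OCc2c(OC)cc3c(c2O)C(=O)O[C@H]3OB2OC(C)(C)C(C)(C)O2)c(O)c1C | intermediate
22 | [(3R)-3,7-dihydroxy-5-methoxy-1-oxo-1,3-dihydroisobenzofuran-6-yl]methyl 2-hydroxy-4-methoxy-3,6-dimethylbenzoate (CNP0398000.1) | COc1cc(C)c(C(=O)OCc2c(OC)cc3c(c2O)C(=O)O[C@H]3O)c(O)c1C | target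

Total step count: 14.
Longest linear sequence: 12 steps (steps 1–6 and 9–14, from 3,5-dimethoxybenzaldehyde). Ring A takes 2 steps (7 and 8) and joins at step 9.

Steps most likely to fail

1. Step 12.
- What may go wrong: weak facial discrimination on a hindered, electron-rich aromatic aldehyde, migration of boron from carbon to oxygen before ring closure, or loss of configuration by deprotonation at the acidic C3–H.
- The fallback uses known reactions only and no C–B bond. It sets out from 15.
- Warming 15 in 2 M HCl–dioxane lets the aldehyde hydrate close on the neighbouring methyl ester and gives the racemic lactol F1.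
- The two lactol enantiomers interconvert through the open formyl acid. A dynamic kinetic resolution by enantioselective acyl transfer (chiral isothiourea benzotetramisole, isobutyric anhydride, toluene, 0 °C) should therefore funnel the material into the (3R)-3-isobutyryloxyphthalide F2. This acylal cannot ring-open and can be purified and enriched by crystallisation.
- Lipase B from Candida antarctica in NaH2PO4/Na2HPO4 buffer (pH 7)–MTBE at 5 °C then cleaves the exocyclic ester at its acyl carbon and leaves C3–O untouched. The route is rejoined at 22.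

2. Step 14.
- What may go wrong: sluggish oxidation of the pinacol boronate at neutral pH, so that lactol already formed stays long in water and erodes by ring–chain tautomerism.
- The fallback changes the boron group rather than the strength of the oxidant. It sets out from 20.
- KHF2 in MeOH–H2O at rt exchanges pinacol for fluoride and gives the potassium (3S)-trifluoroborate F3, a salt that can be purified by precipitation.
- KHSO5 (as 2KHSO5·KHSO4·K2SO4) in acetone–H2O at 0 °C oxidises organotrifluoroborates within minutes and with retention. The time the lactol spends in water is cut to a minimum, and the route is rejoined at 22.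

3. Step 13.
- What may go wrong: binding of fluoride to boron, followed by protodeboronation or epimerisation through the stabilised phthalide anion.
- The fallback removes fluoride from the plan by changing the phenol protection. It sets out from 15.
- MOMCl and i-Pr2NEt in CH2Cl2 give the bis-MOM formyl ester F4.
- The conditions of step 12 convert it into the (3S)-bis-MOM borylphthalide F5.
- TFA in moist CH2Cl2 at 0 °C cleaves both acetals under conditions that pinacol boronates and the electron-poor benzylic ester tolerate. The route is rejoined at 20.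

Further compounds
F1 | step 12 | racemic [3,7-dihydroxy-5-methoxy-1-oxo-1,3-dihydroisobenzofuran-6-yl]methyl 2-hydroxy-4-methoxy-3,6-dimethylbenzoate | COc1cc(C)c(C(=O)OCc2c(OC)cc3c(c2O)C(=O)OC3O)c(O)c1C
F2 | step 12 | [(3R)-7-hydroxy-5-methoxy-3-(2-methylpropanoyloxy)-1-oxo-1,3-dihydroisobenzofuran-6-yl]methyl 2-hydroxy-4-methoxy-3,6-dimethylbenzoate | COc1cc(C)c(C(=O)OCc2c(OC)cc3c(c2O)C(=O)O[C@H]3OC(=O)C(C)C)c(O)c1C
F3 | step 14 | potassium trifluoro[(3S)-7-hydroxy-6-{[(2-hydroxy-4-methoxy-3,6-dimethylbenzoyl)oxy]methyl}-5-methoxy-1-oxo-1,3-dihydroisobenzofuran-3-yl]borate | [K+].COc1cc(C)c(C(=O)OCc2c(OC)cc3c(c2O)C(=O)O[C@H]3[B-](F)(F)F)c(O)c1C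
F4 | step 13 | [4-formyl-6-methoxy-3-(methoxycarbonyl)-2-(methoxymethoxy)phenyl]methyl 4-methoxy-2-(methoxymethoxy)-3,6-dimethylbenzoate | COCOc1c(C)c(OC)cc(C)c1C(=O)OCc1c(OC)cc(C=O)c(C(=O)OC)c1OCOC
F5 | step 13 | [(3S)-5-methoxy-7-(methoxymethoxy)-1-oxo-3-(pinacolboryl)-1,3-dihydroisobenzofuran-6-yl]methyl 4-methoxy-2-(methoxymethoxy)-3,6-dimethylbenzoate | COCOc1c(C)c(OC)cc(C)c1C(=O)OCc1c(OC)cc2c(c1OCOC)C(=O)O[C@H]2B1OC(C)(C)C(C)(C)O1
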